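**Assumptions.** Labdane numbering as in andrographolide. α/β denote the real faces in the usual drawing: C20 on C10 is α, H‑5 and H‑9 are β, the C9 side chain is α, and C19 is the axial α substituent on C4. The target is therefore 2β,3β‑diacetoxy‑19‑oxo‑labda‑7,13E‑dien‑15‑oic acid on the ent‑labdane skeleton, with C4, C5, C9 and C10 configured as in (−)‑andrographolide. TBS = tert‑butyldimethylsilyl. All reagents on the Conditions lines are bought. The route is a paper proposal; none of it has been run.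

**Retrosynthetic overview**
1. Target 19 ⇐ 19‑alcohol 18 ⇐ cis‑2β,3β‑diol 16 ⇐ 2β‑benzoyloxy‑3‑ketone 14 (bulky hydride from the α side gives the axial 3β‑OH).
2. Key disconnection C2–O: [3,3]‑sigmatropic rearrangement of the N‑benzoyloxy‑N‑methyl ene‑hydroxylamine of 3‑ketone 11; metal‑free, so both alkenes survive, and the equatorial 2β product results.
3. Side chain C12–C13: Negishi coupling of a C12 alkylzinc with (E)‑enol triflate 9; C12 is exposed by cleaving the C12=C13 bond of andrographolide.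
4. Δ7 alkene: hydrogen‑atom‑transfer isomerisation of the exocyclic C8=C17 alkene, done before the second alkene is installed.
5. Rings: none is built. Rings A and B, with C4, C5, C9 and C10, are bought intact in (−)‑andrographolide 1; its lactone ring is cut away in step 2.

**Route**

Step 1
Reactants: 1 (−)-andrographolide
Product: 2 19-O-(tert-butyldimethylsilyl)andrographolide
Conditions: TBSCl (1.1 equiv), imidazole, DMF, 0 °C → rt
Reagents that add atoms: tert-butyldimethylsilyl chloride, CC(C)(C)[Si](C)(C)Cl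
Why: Selective silyl ether formation at the only primary hydroxyl (the hindered equatorial 3‑OH and the 14‑OH, which is excised later, react more slowly); no stereocentre is touched.

Step 2
Reactants: 2 19-O-(tert-butyldimethylsilyl)andrographolide
Product: 3 19-(TBS-oxy)-3α-hydroxy-13,14,15,16-tetranorlabd-8(17)-en-12-al
Conditions: KMnO4 (2 equiv), THF/H2O, −10 → 0 °C; aq. NaHSO3
Reagents that add atoms: potassium permanganate, [K+].[O-][Mn](=O)(=O)=O
Why: Permanganate oxidative cleavage (syn‑dihydroxylation, then glycol cleavage) should be fastest at the electron‑poor conjugated C12=C13 bond of the α‑alkylidene lactone, sparing the isolated C8=C17 alkene; C9 is β to the new aldehyde and cannot epimerise.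

Step 3
Reactants: 3 19-(TBS-oxy)-3α-hydroxy-13,14,15,16-tetranorlabd-8(17)-en-12-al
Product: 4 19-(TBS-oxy)-13,14,15,16-tetranorlabd-8(17)-ene-3α,12-diol
Conditions: NaBH4, MeOH, 0 °C
Reagents that add atoms: none
Why: Borohydride reduction of the aldehyde to the primary alcohol; no stereocentre is involved.

Step 4
Reactants: 4 19-(TBS-oxy)-13,14,15,16-tetranorlabd-8(17)-ene-3α,12-diol
Product: 5 19-(TBS-oxy)-13,14,15,16-tetranorlabd-7-ene-3α,12-diol
Conditions: chloro[N,N'-ethylenebis(3,5-di-tert-butylsalicylideneiminato)]cobalt (3 mol %), PhSiH3 (6 mol %), benzene, rt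
Reagents that add atoms: none
Why: Metal‑hydride hydrogen‑atom‑transfer alkene isomerisation: H adds reversibly to C17, and the bulky cobalt complex then takes the accessible secondary H‑7 rather than the tertiary H‑9 next to quaternary C10, giving the trisubstituted Δ7 alkene with C9 intact; it is done here because no second alkene is yet present to trap the C8 radical.

Step 5
Reactants: 5 19-(TBS-oxy)-13,14,15,16-tetranorlabd-7-ene-3α,12-diol
Product: 6 12-iodo-19-(TBS-oxy)-13,14,15,16-tetranorlabd-7-en-3α-ol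
Conditions: I2, PPh3, imidazole, CH2Cl2, 0 °C → rt
Reagents that add atoms: iodine, II
Why: Appel iodination occurs only at the unhindered primary alcohol; the neopentyl‑type secondary 3‑OH does not undergo substitution.

Step 6
Reactants: 6 12-iodo-19-(TBS-oxy)-13,14,15,16-tetranorlabd-7-en-3α-ol
Product: 7 12-iodo-19-(TBS-oxy)-13,14,15,16-tetranorlabd-7-en-3-one
Conditions: Dess–Martin periodinane, NaHCO3, CH2Cl2, rt
Reagents that add atoms: none
Why: Dess–Martin oxidation of the secondary alcohol; the ketone can enolise only toward C2 because C4 is quaternary.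

Step 7
Reactants: 8 methyl acetoacetate
Product: 9 methyl (E)-3-(trifluoromethylsulfonyloxy)but-2-enoate
Conditions: Tf2O, aq. Me4NOH, hexanes, 5 °C → rt
Reagents that add atoms: trifluoromethanesulfonic anhydride, O=S(=O)(OS(=O)(=O)C(F)(F)F)C(F)(F)F
Why: Stereoselective enol triflation: the non‑chelated tetramethylammonium enolate is O‑sulfonylated in its dipole‑minimised geometry, placing OTf trans to the ester (a lithium base would give the Z isomer by chelation).

Step 8
Reactants: 7 12-iodo-19-(TBS-oxy)-13,14,15,16-tetranorlabd-7-en-3-one; 9 methyl (E)-3-(trifluoromethylsulfonyloxy)but-2-enoate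
Product: 11 methyl 19-(TBS-oxy)-3-oxolabda-7,13E-dien-15-oate, via alkylzinc iodide 10 (not isolated)
Conditions: Zn dust (TMSCl/BrCH2CH2Br‑activated), DMA, 40 °C; then 9, Pd(PPh3)4 (5 mol %), LiCl, THF, 50 °C
Reagents that add atoms: none
Why: Zinc insertion into the primary C–I bond tolerates the ketone, and Negishi sp3–sp2 cross‑coupling proceeds with retention at the enol triflate, so C12 ends up trans to the ester (13E).

Step 9
Reactants: 11 methyl 19-(TBS-oxy)-3-oxolabda-7,13E-dien-15-oate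
Product: 14 methyl 2β-benzoyloxy-19-(TBS-oxy)-3-oxolabda-7,13E-dien-15-oate, via ene-hydroxylamine 12 (not isolated), via benzoyloxy imine 13 (not isolated)
Conditions: MeNH–OBz·HCl (1.5 equiv), DMSO, 50 °C
Reagents that add atoms: N-methyl-O-benzoylhydroxylamine hydrochloride, CNOC(=O)c1ccccc1.Cl; water, O (re-forms the C3 carbonyl oxygen when 13 is hydrolysed)
Why: Ketone α‑oxyacylation with an N‑alkyl‑O‑acylhydroxylamine: condensation gives the C2=C3 ene‑hydroxylamine, whose concerted [3,3]‑sigmatropic rearrangement breaks N–O and forms the C2–O bond without touching either alkene; the enolisable C2 centre settles as the equatorial 2β‑benzoate, anti to the axial C20 methyl.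

Step 10
Reactants: 14 methyl 2β-benzoyloxy-19-(TBS-oxy)-3-oxolabda-7,13E-dien-15-oate
Product: 15 methyl 2β-benzoyloxy-3β-hydroxy-19-(TBS-oxy)labda-7,13E-dien-15-oate
Conditions: LiBH(sec-Bu)3 (L‑Selectride, 1.2 equiv), THF, −78 °C; AcOH quench at −78 °C
Reagents that add atoms: none
Why: Ketone reduction under steric approach control: the bulky trialkylborohydride avoids the axial trajectory and attacks from the equatorial (α) side, giving the axial 3β‑alcohol cis to the 2β‑benzoate; any 1,2‑benzoyl shift is erased in step 11.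

Step 11
Reactants: 15 methyl 2β-benzoyloxy-3β-hydroxy-19-(TBS-oxy)labda-7,13E-dien-15-oate
Product: 16 2β,3β-dihydroxy-19-(TBS-oxy)labda-7,13E-dien-15-oic acid
Conditions: LiOH, THF/MeOH/H2O, 50 °C; then 1 M HCl to pH 3
Reagents that add atoms: lithium hydroxide, [Li+].[OH-]
Why: Saponification removes the benzoate and the methyl ester in one operation; the TBS ether, both alkenes and all stereocentres are stable to hydroxide.

Step 12
Reactants: 16 2β,3β-dihydroxy-19-(TBS-oxy)labda-7,13E-dien-15-oic acid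
Product: 17 2β,3β-diacetoxy-19-(TBS-oxy)labda-7,13E-dien-15-oic acid
Conditions: Ac2O, pyridine, DMAP, rt → 40 °C; aq. NaHCO3, then dilute acid work‑up
Reagents that add atoms: acetic anhydride, CC(=O)OC(C)=O
Why: DMAP‑catalysed acetylation of both secondary hydroxyls, including the hindered axial 3β‑OH; the transient mixed anhydride of the acid is hydrolysed on aqueous work‑up.

Step 13
Reactants: 17 2β,3β-diacetoxy-19-(TBS-oxy)labda-7,13E-dien-15-oic acid
Product: 18 2β,3β-diacetoxy-19-hydroxylabda-7,13E-dien-15-oic acid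
Conditions: HF·pyridine, THF/pyridine, 0 °C → rt
Reagents that add atoms: none
Why: Acidic fluoride desilylation leaves the acetates in place; the 3β‑acetate is anti to C19, so no acyl migration to the freed alcohol is possible.

Step 14
Reactants: 18 2β,3β-diacetoxy-19-hydroxylabda-7,13E-dien-15-oic acid
Product: 19 2β,3β-diacetoxy-19-oxolabda-7,13E-dien-15-oic acid (target)
Conditions: Dess–Martin periodinane, NaHCO3, CH2Cl2, 0 °C → rt
Reagents that add atoms: none
Why: Dess–Martin oxidation of the neopentyl primary alcohol to the aldehyde tolerates the free acid, acetates and alkenes; C4 is quaternary, so the aldehyde can neither epimerise nor eliminate.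

**Compound list**
1 | (−)-andrographolide | C1C[C@@]2(C)[C@H](C/C=C/3\[C@@H](COC3=O)O)C(=C)CC[C@@H]2[C@](C)(CO)[C@@H]1O | starting material
2 | 19-O-(tert-butyldimethylsilyl)andrographolide | C1C[C@@]2(C)[C@H](C/C=C/3\[C@@H](COC3=O)O)C(=C)CC[C@@H]2[C@](C)(CO[Si](C)(C)C(C)(C)C)[C@@H]1O | intermediate
3 | 19-(TBS-oxy)-3α-hydroxy-13,14,15,16-tetranorlabd-8(17)-en-12-al | C1C[C@@]2(C)[C@H](CC=O)C(=C)CC[C@@H]2[C@](C)(CO[Si](C)(C)C(C)(C)C)[C@@H]1O | intermediate
4 | 19-(TBS-oxy)-13,14,15,16-tetranorlabd-8(17)-ene-3α,12-diol | C1C[C@@]2(C)[C@H](CCO)C(=C)CC[C@@H]2[C@](C)(CO[Si](C)(C)C(C)(C)C)[C@@H]1O | intermediate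
5 | 19-(TBS-oxy)-13,14,15,16-tetranorlabd-7-ene-3α,12-diol | C1C[C@@]2(C)[C@H](CCO)C(C)=CC[C@@H]2[C@](C)(CO[Si](C)(C)C(C)(C)C)[C@@H]1O | intermediate
6 | 12-iodo-19-(TBS-oxy)-13,14,15,16-tetranorlabd-7-en-3α-ol | C1C[C@@]2(C)[C@H](CCI)C(C)=CC[C@@H]2[C@](C)(CO[Si](C)(C)C(C)(C)C)[C@@H]1O | intermediate
7 | 12-iodo-19-(TBS-oxy)-13,14,15,16-tetranorlabd-7-en-3-one | C1C[C@@]2(C)[C@H](CCI)C(C)=CC[C@@H]2[C@](C)(CO[Si](C)(C)C(C)(C)C)C1=O | intermediate
8 | methyl acetoacetate | COC(=O)CC(C)=O | starting material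
9 | methyl (E)-3-(trifluoromethylsulfonyloxy)but-2-enoate | COC(=O)/C=C(\C)OS(=O)(=O)C(F)(F)F | intermediate
10 | alkylzinc iodide from 7 | C1C[C@@]2(C)[C@H](CC[Zn]I)C(C)=CC[C@@H]2[C@](C)(CO[Si](C)(C)C(C)(C)C)C1=O | intermediate (not isolated)
11 | methyl 19-(TBS-oxy)-3-oxolabda-7,13E-dien-15-oate | C1C[C@@]2(C)[C@H](CC/C(C)=C/C(=O)OC)C(C)=CC[C@@H]2[C@](C)(CO[Si](C)(C)C(C)(C)C)C1=O | intermediate
12 | N-benzoyloxy-N-methyl ene-hydroxylamine (C2=C3) of 11 | C=1C[C@@]2(C)[C@H](CC/C(C)=C/C(=O)OC)C(C)=CC[C@@H]2[C@](C)(CO[Si](C)(C)C(C)(C)C)C1N(C)OC(=O)c3ccccc3 | intermediate (not isolated)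
13 | 2β-benzoyloxy-3-(N-methylimine) of 11 | O=C(c3ccccc3)O[C@H]1C[C@@]2(C)[C@H](CC/C(C)=C/C(=O)OC)C(C)=CC[C@@H]2[C@](C)(CO[Si](C)(C)C(C)(C)C)C1=NC | intermediate (not isolated)
14 | methyl 2β-benzoyloxy-19-(TBS-oxy)-3-oxolabda-7,13E-dien-15-oate | O=C(c3ccccc3)O[C@H]1C[C@@]2(C)[C@H](CC/C(C)=C/C(=O)OC)C(C)=CC[C@@H]2[C@](C)(CO[Si](C)(C)C(C)(C)C)C1=O | intermediate
15 | methyl 2β-benzoyloxy-3β-hydroxy-19-(TBS-oxy)labda-7,13E-dien-15-oate | O=C(c3ccccc3)O[C@H]1C[C@@]2(C)[C@H](CC/C(C)=C/C(=O)OC)C(C)=CC[C@@H]2[C@](C)(CO[Si](C)(C)C(C)(C)C)[C@H]1O | intermediate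
16 | 2β,3β-dihydroxy-19-(TBS-oxy)labda-7,13E-dien-15-oic acid | O[C@H]1C[C@@]2(C)[C@H](CC/C(C)=C/C(=O)O)C(C)=CC[C@@H]2[C@](C)(CO[Si](C)(C)C(C)(C)C)[C@H]1O | intermediate
17 | 2β,3β-diacetoxy-19-(TBS-oxy)labda-7,13E-dien-15-oic acid | CC(=O)O[C@H]1C[C@@]2(C)[C@H](CC/C(C)=C/C(=O)O)C(C)=CC[C@@H]2[C@](C)(CO[Si](C)(C)C(C)(C)C)[C@H]1OC(C)=O | intermediate
18 | 2β,3β-diacetoxy-19-hydroxylabda-7,13E-dien-15-oic acid | CC(=O)O[C@H]1C[C@@]2(C)[C@H](CC/C(C)=C/C(=O)O)C(C)=CC[C@@H]2[C@](C)(CO)[C@H]1OC(C)=O | intermediate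
19 | 2β,3β-diacetoxy-19-oxolabda-7,13E-dien-15-oic acid (CNP0273594.1) | CC(=O)O[C@H]1C[C@@]2(C)[C@H](CC/C(C)=C/C(=O)O)C(C)=CC[C@@H]2[C@](C)(C=O)[C@H]1OC(C)=O | target

**Step count.** 14 steps in total; the longest linear sequence is 13 steps (1 → 19: steps 1–6 and 8–14), with step 7 on a one‑step side branch.

**Steps most likely to fail, with fallbacks**

Step 2 (permanganate must choose C12=C13 over C8=C17 and must not over‑oxidise the aldehyde). The fallback sets out from 2 and uses nucleophilic rather than electrophilic oxidation. Treatment with t‑BuOOLi (THF, −20 °C), which can attack only the Michael‑acceptor alkene, gives 12,13‑epoxy‑19‑O‑TBS‑andrographolide F1. H5IO6 (THF/H2O, 0 °C) then cleaves this glycidic lactone to the aldehyde, and the route is rejoined at 3.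

Step 9 (condensation at the neopentyl 3‑ketone may be slow, and the TBS ether sees a mildly acidic medium). The fallback sets out from 11 and replaces the rearrangement by enolate oxidation. The kinetic C2 enolate (KN(SiMe3)2, THF, −78 °C) is hydroxylated with 2‑(phenylsulfonyl)‑3‑phenyloxaziridine on the face anti to the axial C20 methyl, giving methyl 2β‑hydroxy‑19‑(TBS‑oxy)‑3‑oxolabda‑7,13E‑dien‑15‑oate F2. Benzoylation (BzCl, pyridine, DMAP) returns to the route at 14.

Step 10 (the axial CH2OTBS group on C4 may deflect the hydride and give the equatorial 3α‑alcohol). The fallback sets out from 14 and turns that axial group into a directing group. HF·pyridine removes the silyl group to give methyl 2β‑benzoyloxy‑19‑hydroxy‑3‑oxolabda‑7,13E‑dien‑15‑oate F3. Me4NBH(OAc)3 (MeCN/AcOH, −20 °C) binds to the axial 19‑OH and delivers hydride intramolecularly to the α face of C3, giving methyl 2β‑benzoyloxy‑3β,19‑dihydroxylabda‑7,13E‑dien‑15‑oate F4. Selective silylation of the primary hydroxyl (TBSCl, imidazole) returns to the route at 15.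

**Further compounds**
F1 | step 2 | 12,13-epoxy-19-O-(tert-butyldimethylsilyl)andrographolide (epoxide epimers) | C1C[C@@]2(C)[C@H](CC3OC34[C@@H](COC4=O)O)C(=C)CC[C@@H]2[C@](C)(CO[Si](C)(C)C(C)(C)C)[C@@H]1O
F2 | step 9 | methyl 2β-hydroxy-19-(TBS-oxy)-3-oxolabda-7,13E-dien-15-oate | O[C@H]1C[C@@]2(C)[C@H](CC/C(C)=C/C(=O)OC)C(C)=CC[C@@H]2[C@](C)(CO[Si](C)(C)C(C)(C)C)C1=O
F3 | step 10 | methyl 2β-benzoyloxy-19-hydroxy-3-oxolabda-7,13E-dien-15-oate | O=C(c3ccccc3)O[C@H]1C[C@@]2(C)[C@H](CC/C(C)=C/C(=O)OC)C(C)=CC[C@@H]2[C@](C)(CO)C1=O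
F4 | step 10 | methyl 2β-benzoyloxy-3β,19-dihydroxylabda-7,13E-dien-15-oate | O=C(c3ccccc3)O[C@H]1C[C@@]2(C)[C@H](CC/C(C)=C/C(=O)OC)C(C)=CC[C@@H]2[C@](C)(CO)[C@H]1O
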